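**Retrosynthetic overview**

- The target is two identical 2-acylcyclohexane-1,3,5-trione rings joined by CH2. In each ring, number C1 (C=O), C2 (carries the bridge CH2), C3 (C–OH), C4 (CMe2), C5 (C–OH), C6 (carries the isobutyryl group). The last step only hydrolyses two enol methyl ethers on the C1 oxygens.
- Key disconnection, made in both rings in one operation: ring bonds C3–C4 and C5–C6. This removes the two-carbon unit C4(Me2)–C5(=O) as the enolate of methyl isobutyrate. What remains of each ring (C3, C2, C1, C6 and the isobutyryl carbonyl carbon) is C2–C6 of a 4-methoxy-6-isopropyl-2-pyranone, a temporary ring whose O1–C6 bond becomes the exocyclic acyl C=O.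
- Enabling feature: C4 is a quaternary carbon between two ring carbonyl carbons (C3, C5), and the isobutyryl C=O is 1,3 to the C1 oxygen through C6. The chain C3–C2–C1–C6–C(O)iPr is therefore a 1,3,5-trioxygenated five-carbon unit that can be stored as a 2-pyranone, and its C3 (ring C2) is the most nucleophilic carbon and takes the bridge.
- Ring order: 1,3-dioxin-4-one (bought) → 2-pyranone via an acylketene → two pyranones joined at C3 by formaldehyde → both carbocycles from the bis-pyranone in one flask. The second Claisen closure is the last ring closure of the route; the two carbocycles are equivalent by symmetry.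

Key step: step 5

Remark: the target has no stereocentre and no stereogenic double bond, so it is achiral and needs no stereocontrol; the SMILES given is one enol tautomer.
Remark: enolates and salts of numbered compounds are counted as the compound itself, and in-flask intermediates are written in neutral form.

**Route**

Step 1
Reactants: 1 2,2,6-trimethyl-4H-1,3-dioxin-4-one; 2 2-methylpropanoyl chloride (isobutyryl chloride)
Product: 3 2,2-dimethyl-6-(3-methyl-2-oxobutyl)-4H-1,3-dioxin-4-one
Conditions: 1 (2 equiv), LiHMDS (2 equiv), THF, –78 °C; then 2 (1 equiv), –78 → –20 °C; aq. NH4Cl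
Reagents that add atoms: none
Why: Vinylogous Claisen acylation of the lithium dienolate of the dioxinone at its exocyclic γ-carbon by an acid chloride is a standard entry to 6-(2-oxoalkyl)dioxinones, the second equivalent of dienolate taking up the acidic proton of the product.

Step 2
Reactants: 3 2,2-dimethyl-6-(3-methyl-2-oxobutyl)-4H-1,3-dioxin-4-one
Product: 5 4-hydroxy-6-(propan-2-yl)-2H-pyran-2-one, via acylketene 4 (not isolated)
Conditions: toluene, 110 °C
Reagents that add atoms: none
Why: Thermal retro-[4+2] cleavage of the dioxinone should release acetone and the acylketene, whose δ-keto enol oxygen closes on the ketene carbon (oxa-6π electrocyclisation) to give the 4-hydroxy-2-pyranone, a well-used pyranone synthesis.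

Step 3
Reactants: 5 4-hydroxy-6-(propan-2-yl)-2H-pyran-2-one (2 equiv); 6 formaldehyde
Product: 8 3,3'-methylenebis[4-hydroxy-6-(propan-2-yl)-2H-pyran-2-one], via 3-methylidenepyrandione 7 (not isolated)
Conditions: 37% aq. CH2O (0.5 equiv), EtOH, cat. piperidine/AcOH, 25 → 70 °C
Reagents that add atoms: none
Why: Knoevenagel condensation at C3 (the carbon between the lactone C=O and the enol carbon) followed by Michael addition of a second pyranone to the 3-methylidene-2,4-dione is the tandem that gives dicoumarol-type methylenebis(4-hydroxy-2-pyranones), and C5 and the isopropyl group do not compete.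

Step 4
Reactants: 8 3,3'-methylenebis[4-hydroxy-6-(propan-2-yl)-2H-pyran-2-one]
Product: 9 3,3'-methylenebis[4-methoxy-6-(propan-2-yl)-2H-pyran-2-one]
Conditions: Me2SO4 (2.5 equiv), K2CO3 (3 equiv), acetone, reflux
Reagents that add atoms: dimethyl sulfate, COS(=O)(=O)OC
Why: Williamson-type O-alkylation of the vinylogous acid by the hard electrophile should give the 4-methoxy-2-pyranones, as it does for monomeric 4-hydroxy-6-alkyl-2-pyranones, and it removes the acidic OH groups that would quench the enolate and deactivate the lactone carbonyls in step 5.

Step 5
Reactants: 9 3,3'-methylenebis[4-methoxy-6-(propan-2-yl)-2H-pyran-2-one]; 10 methyl 2-methylpropanoate (methyl isobutyrate, used as its lithium enolate)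
Product: 13 2,2'-methylenebis[5-hydroxy-3-methoxy-6,6-dimethyl-4-(2-methylpropanoyl)cyclohexa-2,4-dien-1-one], via bis-ring-opened keto ester 11 (not isolated), via mono-cyclised keto ester 12 (not isolated)
Conditions: 10 (5 equiv), LDA (4.8 equiv), THF, –78 °C; then 9, –78 °C; then → 25–50 °C; cold 1 M HCl
Reagents that add atoms: none
Why: Proposed new method: the tertiary lithium enolate of 10 should add to the lactone carbonyl C2 of each 4-methoxy-2-pyranone and the tetrahedral alkoxide should collapse with cleavage of C2–O1, so that the ring oxygen leaves as the enolate of the isobutyryl ketone and the new C2 ketone is protected inside a delocalised 1,5-dioxo-dienolate (11, formed on both halves at –78 °C); on warming, the enolate carbon (former pyranone C5) of each half should attack its own α,α-dimethyl ester and expel methoxide (11 → 12 → 13), and the methoxide then deprotonates the 2-acyl-1,3-dione, which makes the closure irreversible. The closest known reaction types are the Fujimoto–Belleau conversion of enol lactones into cyclohexenones by carbon nucleophiles (here ended by a Claisen instead of an aldol step), carbanion-induced ring transformations of 2-pyranones, and the Claisen cyclisation of 3,5,7-trioxo esters to acylphloroglucinols; the use of an ester enolate as a two-carbon unit on a 4-alkoxy-2-pyranone is the untested part. Each carbocycle closes in the 6-(enolexo)-exo-trig mode (Dieckmann-type), helped by the gem-dimethyl (Thorpe–Ingold) effect, and the closure 12 → 13 is the last ring closure of the route. No stereocentre is formed; the only geometric requirement, the cis relation of the C2-derived ketone and C5 across the C3=C4 enol ether, is inherited from the pyranone ring. The step needs 1,2-attack at C2 in preference to conjugate attack at C4 or C6 and to γ-deprotonation of the isopropyl group, which the hard lithium enolate at –78 °C, the donor methoxy group on C4 and the isopropyl-shielded C6 should secure; it also needs closure within each half and not across the bridge, which is secured by opening both lactones with excess enolate before warming, after which the quaternary carbon leaves the Claisen mode as the only six-membered closure (attack on the ester of the other half would need an eight-membered ring).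

Step 6
Reactants: 13 2,2'-methylenebis[5-hydroxy-3-methoxy-6,6-dimethyl-4-(2-methylpropanoyl)cyclohexa-2,4-dien-1-one]
Product: 14 2,2'-methylenebis[3,5-dihydroxy-4,4-dimethyl-6-(2-methylpropanoyl)cyclohexa-2,5-dien-1-one] (target)
Conditions: 2 M aq. HCl, THF, 60 °C
Reagents that add atoms: water, O
Why: Acid hydrolysis of the two vinylogous methyl esters (addition of water at the methoxy-bearing ring carbon, then loss of methanol) should free the enolised triones, the C-acyl groups and the methylene bridge being stable to aqueous acid and any methylene exchange between the halves being degenerate in this symmetric dimer.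

**Compound list**

1 | 2,2,6-trimethyl-4H-1,3-dioxin-4-one | CC1=CC(=O)OC(C)(C)O1 | starting material
2 | 2-methylpropanoyl chloride | CC(C)C(Cl)=O | starting material
3 | 2,2-dimethyl-6-(3-methyl-2-oxobutyl)-4H-1,3-dioxin-4-one | CC(C)C(=O)CC1=CC(=O)OC(C)(C)O1 | intermediate
4 | 6-methyl-3,5-dioxohept-1-en-1-one (acylketene) | CC(C)C(=O)CC(=O)C=C=O | intermediate (not isolated)
5 | 4-hydroxy-6-(propan-2-yl)-2H-pyran-2-one | CC(C)C1=CC(O)=CC(=O)O1 | intermediate
6 | formaldehyde | C=O | starting material
7 | 3-methylidene-6-(propan-2-yl)-2H-pyran-2,4(3H)-dione | CC(C)C1=CC(=O)C(=C)C(=O)O1 | intermediate (not isolated)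
8 | 3,3'-methylenebis[4-hydroxy-6-(propan-2-yl)-2H-pyran-2-one] | CC(C)C1=CC(O)=C(CC2=C(O)C=C(C(C)C)OC2=O)C(=O)O1 | intermediate
9 | 3,3'-methylenebis[4-methoxy-6-(propan-2-yl)-2H-pyran-2-one] | CC(C)C1=CC(OC)=C(CC2=C(OC)C=C(C(C)C)OC2=O)C(=O)O1 | intermediate
10 | methyl 2-methylpropanoate | COC(=O)C(C)C | starting material
11 | dimethyl (4E,4'E)-4,4'-methylenebis(5-methoxy-2,2,8-trimethyl-3,7-dioxonon-4-enoate) | COC(=O)C(C)(C)C(=O)/C(CC(\C(=O)C(C)(C)C(=O)OC)=C(/OC)CC(=O)C(C)C)=C(/OC)CC(=O)C(C)C | intermediate (not isolated)
12 | methyl (4E)-4-{[4-hydroxy-2-methoxy-5,5-dimethyl-3-(2-methylpropanoyl)-6-oxocyclohexa-1,3-dien-1-yl]methyl}-5-methoxy-2,2,8-trimethyl-3,7-dioxonon-4-enoate | CC(C)C(=O)C1=C(O)C(C)(C)C(=O)C(CC(\C(=O)C(C)(C)C(=O)OC)=C(/OC)CC(=O)C(C)C)=C1OC | intermediate (not isolated)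
13 | 2,2'-methylenebis[5-hydroxy-3-methoxy-6,6-dimethyl-4-(2-methylpropanoyl)cyclohexa-2,4-dien-1-one] | CC(C)C(=O)C1=C(O)C(C)(C)C(=O)C(CC2=C(OC)C(C(=O)C(C)C)=C(O)C(C)(C)C2=O)=C1OC | intermediate
14 | 2,2'-methylenebis[3,5-dihydroxy-4,4-dimethyl-6-(2-methylpropanoyl)cyclohexa-2,5-dien-1-one] | CC(C)C(=O)C1=C(O)C(C)(C)C(O)=C(CC2=C(O)C(C)(C)C(O)=C(C(=O)C(C)C)C2=O)C1=O | target

**Step count and risks**

Total step count: 6. Longest linear sequence: 6 steps (1 → 3 → 5 → 8 → 9 → 13 → 14).

Step 5 (Proposed new method). What may go wrong: the ester enolate may act as a base toward the pyranone (γ-deprotonation at the isopropyl methine) or add in conjugate fashion at C6 or C4 instead of at the lactone carbonyl, so that no ring opening takes place. The ring opening may also succeed while the Claisen closure onto the neopentyl-type ester stalls, leaving the open chain to cyclodehydrate to pyranone-type material on acidic work-up, or retro-Michael loss of the bridge may set in on heating. The fallback uses known chemistry only and gives up the late ring construction. It sets out from 2 and 6. Friedel–Crafts C-acylation of phloroglucinol (benzene-1,3,5-triol, commercial) with 2 (AlCl3, nitrobenzene) should give 2-methyl-1-(2,4,6-trihydroxyphenyl)propan-1-one F1. Dearomatising geminal C-methylation of F1 (NaOMe, MeI, MeOH) should give 3,5-dihydroxy-4,4-dimethyl-2-(2-methylpropanoyl)cyclohexa-2,5-dien-1-one F2. Knoevenagel–Michael coupling of two molecules of F2 with 6 (aq. formaldehyde, dilute aq. NaOH) comes back to the route at 14.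

Step 1. What may go wrong: proton transfer from the more acidic product to unreacted dienolate, competing α- or O-acylation, and a second acylation may erode conversion. The fallback sets out from 10 and builds the triketide chain by ester Claisen chemistry instead of through the dioxinone. γ-Acylation of the dianion of methyl acetoacetate (NaH, then n-BuLi, THF, 0 °C; commercial ester) with 10 should give methyl 6-methyl-3,5-dioxoheptanoate F3. Base-induced lactonisation of F3 (DBU, toluene, reflux) comes back to the route at 5, bypassing 3 and 4.

Step 4. What may go wrong: alkylation of the ambident pyronate at O-2 (giving 2-methoxy-4-pyranone units) or at C-3, or incomplete alkylation of the second, strongly hydrogen-bonded enol. The fallback sets out from 8 and comes back at 9 without a new compound. It replaces alkylation of the pyronate dianion by a Mitsunobu redox condensation with methanol (PPh3, DIAD, MeOH, THF, 0 → 25 °C), in which the neutral 4-OH acts as the acidic partner and methanol is the activated one, a mode known to favour O-4 in 4-hydroxy-2-pyranones.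

**Further compounds**

F1 | step 5 | 2-methyl-1-(2,4,6-trihydroxyphenyl)propan-1-one | CC(C)C(=O)c1c(O)cc(O)cc1O
F2 | step 5 | 3,5-dihydroxy-4,4-dimethyl-2-(2-methylpropanoyl)cyclohexa-2,5-dien-1-one | CC(C)C(=O)C1=C(O)C(C)(C)C(O)=CC1=O
F3 | step 1 | methyl 6-methyl-3,5-dioxoheptanoate | COC(=O)CC(=O)CC(=O)C(C)C
F0 | step 4 | none | none
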